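**The easy entry.** I keep a ledger of the starting material, the limiting reagent. Each mole of it is unreacted, target, or lost from target, so I need the unreacted and the lost entries, and the target closes the books.

| flask | starting material | catalyst | temperature | remark | time |
|---|---|---|---|---|---|
| dusk | 0.25 M | 75 mM | 45 °C | run made earlier |  |
| winter | 1 M | 75 mM | 80 °C | run made earlier |  |
| autumn | 0.50 M | 110 mM | 45 °C | run made earlier |  |
| theta | 0.50 M | 75 mM | 110 °C |  | 40 min |
| zeta | 0.50 M | 75 mM | 90 °C |  | 40 min |
| beta | 0.50 M | 75 mM | 70 °C |  | 40 min |
| alpha | 0.50 M | 75 mM | 50 °C |  | 40 min |

- dusk (time / min: target / %): 80.0: 70.1; 180: 91.2; 360: 93.8; 900: 84.8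
- winter (time / min: target / %): 40.0: 98.0; 80.0: 96.1; 120: 93.2; 180: 91.3
- autumn (time / min: target / %): 80.0: 82.5; 180: 97.0; 360: 95.4; 900: 88.7

(each reading ± 0.5 percentage points)

1. the best flask by amount of target, in percent of the starting material charged; "all alike" if 1.5 percentage points covers them all (theta / zeta / beta / alpha / all alike)
2. amount of target at the end, in percent of the starting material charged, theta
3. amount of target at the end, in percent of the starting material charged, zeta
4. amount of target at the end, in percent of the starting material charged, beta
5. amount of target at the end, in percent of the starting material charged, alpha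

**Lost entry.** Late in each run the target falls, and I read that fall as a straight line, a concentration per minute. Dusk loses 0.0417 mM min⁻¹ and autumn 0.0620 mM min⁻¹. That ratio of 1.49 stands near the catalyst ratio of 1.47, but far from the charge ratio of 2.00. Winter, with dusk's catalyst, loses 0.479 mM min⁻¹, and if the charge plays no part, these two readings give an activation energy of about 65.2 kJ mol⁻¹. At 70 °C I then reckon 0.251 mM min⁻¹. This wear rate, the concentration of target lost per minute at 75 mM of catalyst, read as independent of the charge, is what I carry.

**Both ends.** Over 40 min at 0.50 M, I reckon that wear takes 2.01% of the charge in beta. In theta I reckon 21.8%, which is more than in beta. For alpha the unreacted entry stays open in my ledger, so I take the forecast's range there.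

**The forecast.** It names beta as best, with theta 78.5%, zeta 92.9%, beta 96% and alpha 59.5%. Its formation estimate “leaves alpha incomplete”. My closing of theta, with the unreacted entry taken as empty, is 78.2%, close to its figure, though both rest on the same readings.

**The flasks.** The best is beta, with theta 76.7%, zeta 92.5%, beta 97.7% and alpha 62.7%.

    starting material + catalyst → catalyst + target (k = 0.160 M⁻¹ s⁻¹, Ea = 82.0 kJ mol⁻¹)
    catalyst + target → catalyst + over-reaction product (k = 0.00170 M⁻¹ s⁻¹, Ea = 66.0 kJ mol⁻¹)
    crystals ⇌ target, rate k3*(cs3 - [target]) while solid is left; crystals form when [target] > cs3 (solubility = 0.120 M, k = 0.0550 s⁻¹)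
    (constants at 90 °C)

**The comparison.** In beta the making has 95% of its turnover behind it after 20.0 min, while the loss has 50%, and beta ends with 2.06% of over-reaction product against my reckoned 2.01%. For the neighbour at 0.12 M, otherwise beta, the wear rate gives 8.36% of its charge lost. The computed flask holds 6.86% of over-reaction product, less than reckoned, with 92.9% of target and 0% of crystals.

The data stem from a simulated flask for substances that don't exist.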